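The retrosynthesis removes the 7- and 3'-O-benzyl groups and the 3-O-benzoyl group. It then cuts O1–C8a (ring C), C3–O, C2–C3 and the aryl ester C–O bond, which leaves a ring A acetophenone (C4a–C8a, C4, C3) and a ring B benzoic acid (C2).
Enabling feature: on ring A the C5 hydroxyl and the C8 methoxyl are para, so ring A is a 4-methoxyphenol. In its two-electron-oxidised form (C5 dienone, C8 dimethyl ketal) the unsubstituted carbon C8a is the β-position of both the C5 and the C4 carbonyl.
Forward: rings A and B are bought as arenes. Ring A gains its third oxygen by para-hydroxylation, the halves are joined as an aryl ester, the aroyl group is shifted to carbon, and C3 is oxygenated.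
Ring C is closed last: anodic oxidation of ring A is followed by attack of the ring B aroyl enol oxygen on C8a. The ortho phenol is therefore not used up as O1 and remains as 5-OH.
Stereochemistry: the target is achiral. C3 of the open-chain precursor and C8a of the transient adduct are racemic, and both become sp2.
Key step: step 8

Remark: flavone numbering (O1, C2–C4, C4a, C5–C8, C8a, ring B primed) is also used for open-chain precursors, and the open-chain diketones are assumed to equilibrate freely with their enol and cyclic hemiketal forms under the buffered conditions of the ring closure.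

Step 1
Reactants: 1 2',4'-dihydroxyacetophenone
Product: 2 1-[4-(benzyloxy)-2-hydroxyphenyl]ethanone
Conditions: BnBr (1.05 equiv), K2CO3, acetone, reflux
Reagents that add atoms: benzyl bromide, BrCc1ccccc1
Why: Williamson ether synthesis under chelation control: the 2-hydroxyl is hydrogen-bonded to the acetyl carbonyl and is the weaker acid and nucleophile, so one equivalent of benzyl bromide should alkylate only the 4-hydroxyl.

Step 2
Reactants: 2 1-[4-(benzyloxy)-2-hydroxyphenyl]ethanone
Product: 4 1-[4-(benzyloxy)-2,5-dihydroxyphenyl]ethanone, via aryl sulfate 3 (not isolated)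
Conditions: K2S2O8, aq NaOH, pyridine, 0 → 20 °C; then 2 M HCl, 70 °C
Reagents that add atoms: potassium persulfate, [K+].[K+].[O-]S(=O)(=O)OOS(=O)(=O)[O-]
Why: Elbs persulfate oxidation: the phenolate of 2 attacks the peroxide O–O bond through the free carbon para to its oxygen, which places the new oxygen at the future C8, and the aryl sulfate 3 is then hydrolysed by dilute acid that aryl benzyl ethers tolerate.

Step 3
Reactants: 4 1-[4-(benzyloxy)-2,5-dihydroxyphenyl]ethanone
Product: 5 1-[4-(benzyloxy)-2-hydroxy-5-methoxyphenyl]ethanone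
Conditions: MeI (1.1 equiv), K2CO3, acetone, N2, 23 → 50 °C
Reagents that add atoms: iodomethane, CI
Why: Williamson methylation, again under chelation control: of the two phenols of 4 only the new one lacks a hydrogen bond to the ketone, so a slight excess of MeI with a weak base should cap it alone and leave the future 5-OH free.

Step 4
Reactants: 6 3-hydroxy-4,5-dimethoxybenzoic acid
Product: 8 3-(benzyloxy)-4,5-dimethoxybenzoic acid, via benzyl ester 7 (not isolated)
Conditions: BnBr (2.3 equiv), K2CO3, DMF, 60 °C; then 2 M NaOH, MeOH, 60 °C; then HCl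
Reagents that add atoms: benzyl bromide, BrCc1ccccc1; sodium hydroxide, [Na+].[OH-] (its oxygen ends in the carboxyl group)
Why: Exhaustive Williamson and carboxylate benzylation followed by saponification in the same flask: hydroxide cleaves only the benzyl ester of 7, since aryl benzyl and methyl ethers are inert to base.

Step 5
Reactants: 5 1-[4-(benzyloxy)-2-hydroxy-5-methoxyphenyl]ethanone; 8 3-(benzyloxy)-4,5-dimethoxybenzoic acid
Product: 9 2-acetyl-5-(benzyloxy)-4-methoxyphenyl 3-(benzyloxy)-4,5-dimethoxybenzoate
Conditions: N,N'-dicyclohexylcarbodiimide (DCC), 4-(dimethylamino)pyridine (0.1 equiv), CH2Cl2, 0 → 23 °C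
Reagents that add atoms: none
Why: Steglich esterification: the acylpyridinium ion formed from the DCC-activated acid is reactive enough to acylate the chelated phenol, a standard entry to Baker–Venkataraman substrates.

Step 6
Reactants: 9 2-acetyl-5-(benzyloxy)-4-methoxyphenyl 3-(benzyloxy)-4,5-dimethoxybenzoate
Product: 10 1-[4-(benzyloxy)-2-hydroxy-5-methoxyphenyl]-3-[3-(benzyloxy)-4,5-dimethoxyphenyl]propane-1,3-dione
Conditions: KOtBu (2.2 equiv), THF, 0 → 23 °C; then 1 M HCl, 0 °C
Reagents that add atoms: none
Why: Baker–Venkataraman rearrangement: the methyl ketone enolate attacks the neighbouring aryl ester through a six-membered transition state and the O-to-C aroyl shift, which forms C2–C3, is driven by the stabilised diketone enolate and phenolate, while a cold dilute acid quench avoids cyclodehydration.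

Step 7
Reactants: 10 1-[4-(benzyloxy)-2-hydroxy-5-methoxyphenyl]-3-[3-(benzyloxy)-4,5-dimethoxyphenyl]propane-1,3-dione; 11 dibenzoyl peroxide
Product: 12 racemic 1-[4-(benzyloxy)-2-hydroxy-5-methoxyphenyl]-3-[3-(benzyloxy)-4,5-dimethoxyphenyl]-1,3-dioxopropan-2-yl benzoate
Conditions: NaH (1.0 equiv), THF, 0 °C; then 11, 0 → 23 °C, dark; pH 7 buffer
Reagents that add atoms: none
Why: Benzoyloxylation of a 1,3-dicarbonyl enolate with a diacyl peroxide: the C3 methylene is the most acidic site, so one equivalent of NaH should form only its enolate, which attacks the O–O bond of 11 through carbon while the chelated phenol stays protonated; the new C3 stereocentre arises racemic and is erased in step 8.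

Step 8
Reactants: 12 racemic 1-[4-(benzyloxy)-2-hydroxy-5-methoxyphenyl]-3-[3-(benzyloxy)-4,5-dimethoxyphenyl]-1,3-dioxopropan-2-yl benzoate
Product: 15 7-(benzyloxy)-2-[3-(benzyloxy)-4,5-dimethoxyphenyl]-5-hydroxy-8-methoxy-4-oxo-4H-chromen-3-yl benzoate, via quinone monoketal 13 (not isolated), via oxa-Michael adduct 14 (not isolated)
Conditions: graphite anode, Pt cathode, undivided cell, constant current, 2.1 F mol−1, LiClO4 (0.1 M), NaHCO3 (solid), MeOH–CH2Cl2 (4:1), 0 °C; current off, 23 °C; filter, pyridinium p-toluenesulfonate (PPTS, 0.2 equiv), 23 °C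
Reagents that add atoms: methanol, CO (supplies the second C8 methoxyl of 13 and 14; one of the two methoxyls leaves again on the way to 15)
Why: Proposed new method: the 4-methoxyphenol of ring A is the most easily oxidised group of 12 (ring B is an acyl-deactivated trialkoxyarene), so loss of two electrons and a proton at the anode gives a phenoxenium ion that methanol captures at C8, para to the C5 oxygen, to form quinone monoketal 13, in which C8a is the β-carbon of both the C5 and the C4 carbonyl. The bicarbonate buffer enolises the acidic C3–H, and the oxygen of the ring B aroyl group adds to C8a in a 6-endo-trig oxa-Michael closure that forms O1–C8a and ring C and gives 14; attack through C3 or through the C4 oxygen would need a four-membered ring. Once the current is off, PPTS ionises the C8 ketal, the C8a proton is lost and the dienone tautomerises, which returns the arene with the 8-methoxyl and the chelated 5-hydroxyl and makes the reversible addition irreversible. The closest known reaction types are the anodic conversion of 4-methoxyphenols into quinone monoketals and the conjugate addition–aromatisation of nucleophiles on quinone monoketals and 2-acylquinones, whereas their combination into a chromone closure has no precedent. No stereocentre survives: C3 becomes sp2 and the C8a centre of racemic 14 is erased on aromatisation, so nothing has to be controlled. The step needs closure at C8a in preference to dehydrative condensation of the C5 phenol with C2, to attack at C6–C7 and to capture by solvent, and this is secured by withholding acid until the phenol is used up, by the donor-substituted and geometrically remote C6–C7 alkene, by the reversibility of methanol addition set against the conjugated pyranone gained on the intramolecular path, and by keeping the ketal in 14 until electrolysis ends so that the oxidisable phenol 15 never meets the anode.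

Step 9
Reactants: 15 7-(benzyloxy)-2-[3-(benzyloxy)-4,5-dimethoxyphenyl]-5-hydroxy-8-methoxy-4-oxo-4H-chromen-3-yl benzoate
Product: 16 7-(benzyloxy)-2-[3-(benzyloxy)-4,5-dimethoxyphenyl]-3,5-dihydroxy-8-methoxy-4H-chromen-4-one
Conditions: K2CO3 (2 equiv), MeOH–THF, Ar, 0 → 23 °C; then 1 M HCl
Reagents that add atoms: none
Why: Carbonate-mediated methanolysis (transesterification): the 3-benzoate is an enol ester with a good leaving group and should be cleaved at room temperature, whereas the ethers and the pyranone are untouched.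

Step 10
Reactants: 16 7-(benzyloxy)-2-[3-(benzyloxy)-4,5-dimethoxyphenyl]-3,5-dihydroxy-8-methoxy-4H-chromen-4-one
Product: 17 3,5,7-trihydroxy-2-(3-hydroxy-4,5-dimethoxyphenyl)-8-methoxy-4H-chromen-4-one (CNP0225742.0)
Conditions: H2 (1 atm), 10% Pd/C, EtOAc–MeOH, 23 °C
Reagents that add atoms: none
Why: Catalytic hydrogenolysis of aryl benzyl ethers: both benzylic C–O bonds are cleaved at one atmosphere of hydrogen, conditions under which the tetrasubstituted C2–C3 bond of the aromatic pyranone and the methyl ethers of a flavonol persist.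

Compound list
1 | 2',4'-dihydroxyacetophenone | CC(=O)c1ccc(O)cc1O | starting material
2 | 1-[4-(benzyloxy)-2-hydroxyphenyl]ethanone | CC(=O)c1ccc(OCc2ccccc2)cc1O | intermediate
3 | potassium 5-acetyl-2-(benzyloxy)-4-hydroxyphenyl sulfate (aryl sulfate, not isolated) | CC(=O)c1cc(OS(=O)(=O)[O-])c(OCc2ccccc2)cc1O.[K+] | intermediate
4 | 1-[4-(benzyloxy)-2,5-dihydroxyphenyl]ethanone | CC(=O)c1cc(O)c(OCc2ccccc2)cc1O | intermediate
5 | 1-[4-(benzyloxy)-2-hydroxy-5-methoxyphenyl]ethanone | CC(=O)c1cc(OC)c(OCc2ccccc2)cc1O | intermediate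
6 | 3-hydroxy-4,5-dimethoxybenzoic acid | COc1cc(C(=O)O)cc(O)c1OC | starting material
7 | benzyl 3-(benzyloxy)-4,5-dimethoxybenzoate (benzyl ester, not isolated) | COc1cc(C(=O)OCc2ccccc2)cc(OCc2ccccc2)c1OC | intermediate
8 | 3-(benzyloxy)-4,5-dimethoxybenzoic acid | COc1cc(C(=O)O)cc(OCc2ccccc2)c1OC | intermediate
9 | 2-acetyl-5-(benzyloxy)-4-methoxyphenyl 3-(benzyloxy)-4,5-dimethoxybenzoate | CC(=O)c1cc(OC)c(OCc2ccccc2)cc1OC(=O)c1cc(OCc2ccccc2)c(OC)c(OC)c1 | intermediate
10 | 1-[4-(benzyloxy)-2-hydroxy-5-methoxyphenyl]-3-[3-(benzyloxy)-4,5-dimethoxyphenyl]propane-1,3-dione | COc1cc(C(=O)CC(=O)c2cc(OCc3ccccc3)c(OC)c(OC)c2)c(O)cc1OCc1ccccc1 | intermediate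
11 | dibenzoyl peroxide | O=C(OOC(=O)c1ccccc1)c1ccccc1 | starting material
12 | racemic 1-[4-(benzyloxy)-2-hydroxy-5-methoxyphenyl]-3-[3-(benzyloxy)-4,5-dimethoxyphenyl]-1,3-dioxopropan-2-yl benzoate | COc1cc(C(=O)C(OC(=O)c2ccccc2)C(=O)c2cc(OCc3ccccc3)c(OC)c(OC)c2)c(O)cc1OCc1ccccc1 | intermediate
13 | racemic 1-[4-(benzyloxy)-3,3-dimethoxy-6-oxocyclohexa-1,4-dien-1-yl]-3-[3-(benzyloxy)-4,5-dimethoxyphenyl]-1,3-dioxopropan-2-yl benzoate (quinone monoketal, not isolated) | COC1(OC)C=C(C(=O)C(OC(=O)c2ccccc2)C(=O)c2cc(OCc3ccccc3)c(OC)c(OC)c2)C(=O)C=C1OCc1ccccc1 | intermediate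
14 | racemic 7-(benzyloxy)-2-[3-(benzyloxy)-4,5-dimethoxyphenyl]-5-hydroxy-8,8-dimethoxy-4-oxo-8,8a-dihydro-4H-chromen-3-yl benzoate (oxa-Michael adduct drawn as its C5 enol, not isolated) | COC1(OC)C(OCc2ccccc2)=CC(O)=C2C(=O)C(OC(=O)c3ccccc3)=C(c3cc(OCc4ccccc4)c(OC)c(OC)c3)OC12 | intermediate
15 | 7-(benzyloxy)-2-[3-(benzyloxy)-4,5-dimethoxyphenyl]-5-hydroxy-8-methoxy-4-oxo-4H-chromen-3-yl benzoate | COc1c(OCc2ccccc2)cc(O)c2c(=O)c(OC(=O)c3ccccc3)c(-c3cc(OCc4ccccc4)c(OC)c(OC)c3)oc12 | intermediate
16 | 7-(benzyloxy)-2-[3-(benzyloxy)-4,5-dimethoxyphenyl]-3,5-dihydroxy-8-methoxy-4H-chromen-4-one | COc1c(OCc2ccccc2)cc(O)c2c(=O)c(O)c(-c3cc(OCc4ccccc4)c(OC)c(OC)c3)oc12 | intermediate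
17 | 3,5,7-trihydroxy-2-(3-hydroxy-4,5-dimethoxyphenyl)-8-methoxy-4H-chromen-4-one | COc1cc(-c2oc3c(OC)c(O)cc(O)c3c(=O)c2O)cc(O)c1OC | target

Total step count: 10. Longest linear sequence: 9 steps (steps 1–3 and 5–10); the ring B branch is step 4.

Steps most likely to fail

Step 8. Several processes could spoil the closure:
- solvent methanol may capture the doubly activated dienone at C8a before the enolate does;
- ring-closed material may be oxidised further;
- the tricarbonyl chain may suffer retro-Claisen cleavage in methanol;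
- dehydrative closure through the C5 phenol may occur before the oxidation is complete.

The fallback uses known chemistry. It makes the same O1–C8a bond by displacing a halide instead of oxidising a C–H bond. It sets out from 4 and comes back at 15. Hydroquinone 4 is oxidised with Ag2O (MgSO4, CH2Cl2) to 2-acetyl-5-(benzyloxy)cyclohexa-2,5-diene-1,4-dione F1. HBr (1 equiv, AcOH–CH2Cl2, 0 °C) adds at the ring carbon next to the acetyl group, the established site of attack on 2-acylquinones, and gives 1-[4-(benzyloxy)-2-bromo-3,6-dihydroxyphenyl]ethanone F2. MeI/K2CO3 then methylates the unchelated hydroxyl to give 1-[4-(benzyloxy)-2-bromo-6-hydroxy-3-methoxyphenyl]ethanone F3. The chemistry of steps 5–7 is repeated on this series. DCC coupling with acid 8 gives 2-acetyl-5-(benzyloxy)-3-bromo-4-methoxyphenyl 3-(benzyloxy)-4,5-dimethoxybenzoate F4. KOtBu shifts the aroyl group to carbon to give 1-[4-(benzyloxy)-2-bromo-6-hydroxy-3-methoxyphenyl]-3-[3-(benzyloxy)-4,5-dimethoxyphenyl]propane-1,3-dione F5. NaH and peroxide 11 give racemic 1-[4-(benzyloxy)-2-bromo-6-hydroxy-3-methoxyphenyl]-3-[3-(benzyloxy)-4,5-dimethoxyphenyl]-1,3-dioxopropan-2-yl benzoate F6. Intramolecular Ullmann-type O-arylation of the diketone enolate (CuI cat., K2CO3, DMF, 90 °C), a known way from 1-(2-bromoaryl)-1,3-diketones to chromones, closes ring C and delivers 15.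

Step 7. The peroxide may oxidise or O-benzoylate the electron-rich free phenol in competition with the enolate. A second benzoyloxylation at C3 is possible, and the ring may close through the C5 phenol during work-up. The fallback sets out from 9 and comes back at 12; it installs the C3 oxygen while the phenol is still masked as the aroyl ester. Ester 9 is brominated at the acetyl carbon with CuBr2 (EtOAc–CHCl3, reflux) to give 5-(benzyloxy)-2-(bromoacetyl)-4-methoxyphenyl 3-(benzyloxy)-4,5-dimethoxybenzoate F7. Potassium benzoate (DMF, 23 °C) displaces the bromide to give 2-[(benzoyloxy)acetyl]-5-(benzyloxy)-4-methoxyphenyl 3-(benzyloxy)-4,5-dimethoxybenzoate F8. A Baker–Venkataraman shift (LiN(SiMe3)2, THF, −78 → 0 °C), long used on ω-oxygenated 2-aroyloxyacetophenones, gives 12. Steps 6 and 7 are thereby replaced and no peroxide meets a free phenol.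

Step 2. Persulfate oxidations typically suffer from low conversion and oxidative degradation of the phenolate. The benzylated phenolate may dissolve poorly in aqueous base, and part of the benzyl ether may be lost during the acid hydrolysis. The fallback sets out from 2 and comes back at 5, replacing oxidation and methylation by halogenation and C–O coupling. Phenol 2 is brominated para to the hydroxyl with NBS (MeCN, 0 °C) to give 1-[4-(benzyloxy)-5-bromo-2-hydroxyphenyl]ethanone F9. Ullmann-type methoxylation (NaOMe, CuBr cat., DMF–MeOH, 110 °C), the reaction type that turns bromophenols into methoxyphenols, gives 5 directly, so steps 2 and 3 are bypassed.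

Further compounds
F1 | step 8 | 2-acetyl-5-(benzyloxy)cyclohexa-2,5-diene-1,4-dione | CC(=O)C1=CC(=O)C(OCc2ccccc2)=CC1=O
F2 | step 8 | 1-[4-(benzyloxy)-2-bromo-3,6-dihydroxyphenyl]ethanone | CC(=O)c1c(Br)c(O)c(OCc2ccccc2)cc1O
F3 | step 8 | 1-[4-(benzyloxy)-2-bromo-6-hydroxy-3-methoxyphenyl]ethanone | CC(=O)c1c(Br)c(OC)c(OCc2ccccc2)cc1O
F4 | step 8 | 2-acetyl-5-(benzyloxy)-3-bromo-4-methoxyphenyl 3-(benzyloxy)-4,5-dimethoxybenzoate | CC(=O)c1c(Br)c(OC)c(OCc2ccccc2)cc1OC(=O)c1cc(OCc2ccccc2)c(OC)c(OC)c1
F5 | step 8 | 1-[4-(benzyloxy)-2-bromo-6-hydroxy-3-methoxyphenyl]-3-[3-(benzyloxy)-4,5-dimethoxyphenyl]propane-1,3-dione | COc1c(OCc2ccccc2)cc(O)c(C(=O)CC(=O)c2cc(OCc3ccccc3)c(OC)c(OC)c2)c1Br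
F6 | step 8 | racemic 1-[4-(benzyloxy)-2-bromo-6-hydroxy-3-methoxyphenyl]-3-[3-(benzyloxy)-4,5-dimethoxyphenyl]-1,3-dioxopropan-2-yl benzoate | COc1c(OCc2ccccc2)cc(O)c(C(=O)C(OC(=O)c2ccccc2)C(=O)c2cc(OCc3ccccc3)c(OC)c(OC)c2)c1Br
F7 | step 7 | 5-(benzyloxy)-2-(bromoacetyl)-4-methoxyphenyl 3-(benzyloxy)-4,5-dimethoxybenzoate | O=C(CBr)c1cc(OC)c(OCc2ccccc2)cc1OC(=O)c1cc(OCc2ccccc2)c(OC)c(OC)c1
F8 | step 7 | 2-[(benzoyloxy)acetyl]-5-(benzyloxy)-4-methoxyphenyl 3-(benzyloxy)-4,5-dimethoxybenzoate | O=C(COC(=O)c1ccccc1)c1cc(OC)c(OCc2ccccc2)cc1OC(=O)c1cc(OCc2ccccc2)c(OC)c(OC)c1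
F9 | step 2 | 1-[4-(benzyloxy)-5-bromo-2-hydroxyphenyl]ethanone | CC(=O)c1cc(Br)c(OCc2ccccc2)cc1O
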